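**Retrosynthetic overview**

1. The target ⇐ its deca-benzyl ether (BCl3/pentamethylbenzene). The stilbene C=C ⇐ Horner–Wadsworth–Emmons reaction of a bis-dihydrobenzofuran 6-carbaldehyde with a 2,4-bis(benzyloxy)benzyl phosphonate.
2. Second dihydrobenzofuran (unit 2): 3-aryl group ⇐ decarboxylative arylation of a 3-carboxylic acid; O1–C2 bond ⇐ acid-mediated ring closure; C2–C3 bond ⇐ key intermolecular Evans syn-aldol joining the 5-carbaldehyde of unit 1 to an (R)-oxazolidinone arylacetyl imide.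
3. Unit 1 ⇐ the same aldol / ring closure / decarboxylative arylation sequence from a second arylacetyl imide and 2,4-bis(benzyloxy)benzaldehyde.
4. Both arylacetyl imides ⇐ bromodihydroxybenzoates (MOM/benzyl protection, Negishi coupling with Reformatsky reagents, acylation of (R)-4-benzyloxazolidin-2-one).
5. Ring order: all benzene rings are bought; furan ring of unit 1 first, then furan ring of unit 2. In each unit the aldol sets C3, ring closure relays it to C2 (trans), and the arylation re-sets C3 trans to C2.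

Assumption: the benzyl-protected building blocks and the two bromodihydroxybenzoates are bought as catalogue items.

Abbreviation used in names: U1 = (2R,3R)-6-(benzyloxy)-2-[2,4-bis(benzyloxy)phenyl]-3-[3,5-bis(benzyloxy)phenyl]-2,3-dihydro-1-benzofuran-5-yl.

**Route**

Step 1
Reactants: 1 methyl 5-bromo-2,4-dihydroxybenzoate
Product: 2 methyl 5-bromo-2-hydroxy-4-(methoxymethoxy)benzoate
Conditions: MOMCl (1.1 equiv), i-Pr2NEt, CH2Cl2, 0 °C
Reagents that add atoms: chloromethyl methyl ether COCCl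
Why: Williamson-type etherification in which only the 4-OH reacts, because the 2-OH is held in a hydrogen bond to the ester carbonyl.

Step 2
Reactants: 2 methyl 5-bromo-2-hydroxy-4-(methoxymethoxy)benzoate
Product: 3 methyl 2-(benzyloxy)-5-bromo-4-(methoxymethoxy)benzoate
Conditions: BnBr, K2CO3, DMF, 60 °C
Reagents that add atoms: benzyl bromide BrCc1ccccc1
Why: Williamson etherification of the remaining hydrogen-bonded phenol under forcing carbonate/DMF conditions that leave the MOM ether and the ester untouched.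

Step 3
Reactants: 3 methyl 2-(benzyloxy)-5-bromo-4-(methoxymethoxy)benzoate
Product: 4 methyl 2-(benzyloxy)-5-(2-ethoxy-2-oxoethyl)-4-(methoxymethoxy)benzoate
Conditions: Pd2(dba)3 (2.5 mol%), XPhos (10 mol%), BrZnCH2CO2Et (from BrCH2CO2Et and Zn), THF, 65 °C
Reagents that add atoms: (2-ethoxy-2-oxoethyl)zinc bromide CCOC(=O)C[Zn]Br
Why: Negishi coupling of a Reformatsky reagent, in which the Pd/XPhos catalyst inserts into the electron-rich C–Br bond and the neutral zinc enolate delivers the CH2CO2Et group without attacking the methyl ester.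

Step 4
Reactants: 4 methyl 2-(benzyloxy)-5-(2-ethoxy-2-oxoethyl)-4-(methoxymethoxy)benzoate
Product: 5 2-[4-(benzyloxy)-5-(methoxycarbonyl)-2-(methoxymethoxy)phenyl]acetic acid
Conditions: LiOH·H2O (1.2 equiv), THF/H2O, 0 °C; then HCl (aq.)
Reagents that add atoms: lithium hydroxide [Li+].[OH-]
Why: Saponification that is selective because the unhindered aliphatic ethyl ester hydrolyses far faster than the benzoate, which carries an ortho benzyloxy group and two donor oxygens.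

Step 5
Reactants: 5 2-[4-(benzyloxy)-5-(methoxycarbonyl)-2-(methoxymethoxy)phenyl]acetic acid and 6 (R)-4-benzyloxazolidin-2-one
Product: 8 (R)-4-benzyl-3-{2-[4-(benzyloxy)-5-(methoxycarbonyl)-2-(methoxymethoxy)phenyl]acetyl}oxazolidin-2-one, via mixed pivalic anhydride 7 (not isolated)
Conditions: t-BuCOCl, Et3N, THF, −20 °C; then 6, LiCl, rt
Reagents that add atoms: none
Why: N-acylation of the oxazolidinone through the mixed pivalic anhydride (LiCl/Et3N variant) installs the Evans auxiliary under mild conditions.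

Step 6
Reactants: 8 (R)-4-benzyl-3-{2-[4-(benzyloxy)-5-(methoxycarbonyl)-2-(methoxymethoxy)phenyl]acetyl}oxazolidin-2-one and 9 2,4-bis(benzyloxy)benzaldehyde
Product: 12 (R)-4-benzyl-3-[(2R,3R)-2-[4-(benzyloxy)-5-(methoxycarbonyl)-2-(methoxymethoxy)phenyl]-3-[2,4-bis(benzyloxy)phenyl]-3-hydroxypropanoyl]oxazolidin-2-one, via Z-dibutylboron enolate 10 (not isolated), via dibutylboron aldolate 11 (not isolated)
Conditions: Bu2BOTf, i-Pr2NEt, CH2Cl2, 0 °C; 9, −78 → 0 °C; then pH 7 buffer, MeOH, H2O2, 0 °C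
Reagents that add atoms: none
Why: Evans syn-aldol reaction in which the Z-boron enolate reacts through a Zimmerman–Traxler chair on the face away from the benzyl group of the (R)-auxiliary, giving the (2R,3R) adduct and fixing the carbon that becomes C3 of the ring.

Step 7
Reactants: 12 (R)-4-benzyl-3-[(2R,3R)-2-[4-(benzyloxy)-5-(methoxycarbonyl)-2-(methoxymethoxy)phenyl]-3-[2,4-bis(benzyloxy)phenyl]-3-hydroxypropanoyl]oxazolidin-2-one
Product: 14 methyl (2R,3R)-3-{[(R)-4-benzyl-2-oxooxazolidin-3-yl]carbonyl}-6-(benzyloxy)-2-[2,4-bis(benzyloxy)phenyl]-2,3-dihydro-1-benzofuran-5-carboxylate, via free phenol 13 (not isolated)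
Conditions: p-TsOH·H2O (0.3 equiv), MeOH/CH2Cl2, 40 °C; then CH2Cl2, 4 Å MS, rt
Reagents that add atoms: none
Why: Acid-catalysed MOM cleavage and SN1 cyclodehydration, in which the carbinol ionises to a 2,4-dialkoxybenzylic cation that the ortho phenol captures reversibly, so the ring closes to the thermodynamically preferred trans isomer and the untouched C3 centre dictates 2R.

Step 8
Reactants: 14 methyl (2R,3R)-3-{[(R)-4-benzyl-2-oxooxazolidin-3-yl]carbonyl}-6-(benzyloxy)-2-[2,4-bis(benzyloxy)phenyl]-2,3-dihydro-1-benzofuran-5-carboxylate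
Product: 16 (2R,3R)-6-(benzyloxy)-2-[2,4-bis(benzyloxy)phenyl]-5-(methoxycarbonyl)-2,3-dihydro-1-benzofuran-3-carboxylic acid, via peroxy acid 15 (not isolated)
Conditions: LiOH·H2O, H2O2 (30%), THF/H2O, 0 °C; then Na2SO3 (aq.); HCl (aq.)
Reagents that add atoms: hydrogen peroxide OO
Why: Evans auxiliary cleavage with LiOOH, where hydroperoxide attacks the exocyclic imide carbonyl selectively and leaves the aryl methyl ester and the trans ring intact.

Step 9
Reactants: 16 (2R,3R)-6-(benzyloxy)-2-[2,4-bis(benzyloxy)phenyl]-5-(methoxycarbonyl)-2,3-dihydro-1-benzofuran-3-carboxylic acid and 17 1,3-bis(benzyloxy)-5-bromobenzene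
Product: 18 methyl (2R,3R)-6-(benzyloxy)-2-[2,4-bis(benzyloxy)phenyl]-3-[3,5-bis(benzyloxy)phenyl]-2,3-dihydro-1-benzofuran-5-carboxylate
Conditions: Ir[dF(CF3)ppy]2(dtbbpy)PF6 (2 mol%), NiCl2·glyme (10 mol%), dtbbpy (15 mol%), Cs2CO3, DMF, blue LEDs, rt
Reagents that add atoms: none
Why: Nickel/photoredox decarboxylative arylation, in which oxidation of the caesium carboxylate and loss of CO2 give a C3 benzylic radical that the aryl-nickel species captures and couples on the face opposite the C2 aryl group, so the fixed 2R centre sets 3R (any minor cis isomer is removed by chromatography, not equilibrated).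

Step 10
Reactants: 18 methyl (2R,3R)-6-(benzyloxy)-2-[2,4-bis(benzyloxy)phenyl]-3-[3,5-bis(benzyloxy)phenyl]-2,3-dihydro-1-benzofuran-5-carboxylate
Product: 19 [(2R,3R)-6-(benzyloxy)-2-[2,4-bis(benzyloxy)phenyl]-3-[3,5-bis(benzyloxy)phenyl]-2,3-dihydro-1-benzofuran-5-yl]methanol
Conditions: i-Bu2AlH (3 equiv), CH2Cl2, −78 → 0 °C; potassium sodium tartrate (aq.)
Reagents that add atoms: none
Why: Hydride reduction of the aryl ester to the benzylic alcohol, with ethers and the ring inert to i-Bu2AlH at low temperature.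

Step 11
Reactants: 19 [(2R,3R)-6-(benzyloxy)-2-[2,4-bis(benzyloxy)phenyl]-3-[3,5-bis(benzyloxy)phenyl]-2,3-dihydro-1-benzofuran-5-yl]methanol
Product: 20 (2R,3R)-6-(benzyloxy)-2-[2,4-bis(benzyloxy)phenyl]-3-[3,5-bis(benzyloxy)phenyl]-2,3-dihydro-1-benzofuran-5-carbaldehyde
Conditions: MnO2 (activated), CH2Cl2, rt
Reagents that add atoms: none
Why: MnO2 oxidation is selective for the benzylic alcohol and stops at the aldehyde under neutral conditions.

Step 12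
Reactants: 21 methyl 4-bromo-3,5-dihydroxybenzoate
Product: 22 methyl 4-bromo-3,5-bis(methoxymethoxy)benzoate
Conditions: MOMCl (2.5 equiv), i-Pr2NEt, CH2Cl2, 0 °C → rt
Reagents that add atoms: chloromethyl methyl ether COCCl
Why: Williamson-type protection of both phenols as MOM ethers, which keeps the ring symmetrical.

Step 13
Reactants: 22 methyl 4-bromo-3,5-bis(methoxymethoxy)benzoate
Product: 23 methyl 4-[2-(benzyloxy)-2-oxoethyl]-3,5-bis(methoxymethoxy)benzoate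
Conditions: Pd2(dba)3 (2.5 mol%), XPhos (10 mol%), BrZnCH2CO2Bn (from BrCH2CO2Bn and Zn), THF, 65 °C
Reagents that add atoms: [2-(benzyloxy)-2-oxoethyl]zinc bromide O=C(C[Zn]Br)OCc1ccccc1
Why: Negishi coupling of a Reformatsky reagent, where the para ester speeds oxidative addition into the doubly ortho-substituted bromide and the bulky biaryl phosphine tolerates the hindrance.

Step 14
Reactants: 23 methyl 4-[2-(benzyloxy)-2-oxoethyl]-3,5-bis(methoxymethoxy)benzoate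
Product: 24 2-[4-(methoxycarbonyl)-2,6-bis(methoxymethoxy)phenyl]acetic acid
Conditions: H2 (1 atm), 10% Pd/C, EtOAc, rt
Reagents that add atoms: none
Why: Hydrogenolysis cleaves only the benzyl ester, since no other benzyl group or halide is present, and leaves the MOM ethers and the methyl ester.

Step 15
Reactants: 24 2-[4-(methoxycarbonyl)-2,6-bis(methoxymethoxy)phenyl]acetic acid and 6 (R)-4-benzyloxazolidin-2-one
Product: 26 (R)-4-benzyl-3-{2-[4-(methoxycarbonyl)-2,6-bis(methoxymethoxy)phenyl]acetyl}oxazolidin-2-one, via mixed pivalic anhydride 25 (not isolated)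
Conditions: t-BuCOCl, Et3N, THF, −20 °C; then 6, LiCl, rt
Reagents that add atoms: none
Why: N-acylation of the oxazolidinone through the mixed pivalic anhydride, as in step 5.

Step 16
Reactants: 26 (R)-4-benzyl-3-{2-[4-(methoxycarbonyl)-2,6-bis(methoxymethoxy)phenyl]acetyl}oxazolidin-2-one and 20 (2R,3R)-6-(benzyloxy)-2-[2,4-bis(benzyloxy)phenyl]-3-[3,5-bis(benzyloxy)phenyl]-2,3-dihydro-1-benzofuran-5-carbaldehyde
Product: 29 (R)-4-benzyl-3-[(2R,3R)-3-hydroxy-2-[4-(methoxycarbonyl)-2,6-bis(methoxymethoxy)phenyl]-3-(U1)propanoyl]oxazolidin-2-one, via Z-dibutylboron enolate 27 (not isolated), via dibutylboron aldolate 28 (not isolated)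
Conditions: Bu2BOTf, i-Pr2NEt, CH2Cl2, 0 °C; 20, −78 → 0 °C; then pH 7 buffer, MeOH, H2O2, 0 °C
Reagents that add atoms: none
Why: Evans syn-aldol reaction as the key fragment union, in which the Z-boron enolate adds to the aldehyde through the Zimmerman–Traxler chair under control of the (R)-auxiliary, forming the C2–C3 bond of the second ring as the (2R,3R) adduct independently of the remote centres of unit 1.

Step 17
Reactants: 29 (R)-4-benzyl-3-[(2R,3R)-3-hydroxy-2-[4-(methoxycarbonyl)-2,6-bis(methoxymethoxy)phenyl]-3-(U1)propanoyl]oxazolidin-2-one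
Product: 31 methyl (2R,3R)-3-{[(R)-4-benzyl-2-oxooxazolidin-3-yl]carbonyl}-4-hydroxy-2-(U1)-2,3-dihydro-1-benzofuran-6-carboxylate, via resorcinol aldol 30 (not isolated)
Conditions: p-TsOH·H2O (0.3 equiv), MeOH/CH2Cl2, 40 °C; then CH2Cl2, 4 Å MS, rt
Reagents that add atoms: none
Why: Acid-catalysed MOM cleavage and SN1 cyclodehydration as in step 7, in which either of the two equivalent phenols reversibly captures the benzylic cation (stabilised by the ortho benzyloxy and para ring oxygen of unit 1), giving the trans ring with 2R fixed by the untouched C3 centre.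

Step 18
Reactants: 31 methyl (2R,3R)-3-{[(R)-4-benzyl-2-oxooxazolidin-3-yl]carbonyl}-4-hydroxy-2-(U1)-2,3-dihydro-1-benzofuran-6-carboxylate
Product: 32 methyl (2R,3R)-3-{[(R)-4-benzyl-2-oxooxazolidin-3-yl]carbonyl}-4-(benzyloxy)-2-(U1)-2,3-dihydro-1-benzofuran-6-carboxylate
Conditions: BnBr, K2CO3, acetone, 40 °C
Reagents that add atoms: benzyl bromide BrCc1ccccc1
Why: Williamson etherification of the remaining phenol under mild carbonate conditions, which the trans imide (the thermodynamic epimer) survives unchanged.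

Step 19
Reactants: 32 methyl (2R,3R)-3-{[(R)-4-benzyl-2-oxooxazolidin-3-yl]carbonyl}-4-(benzyloxy)-2-(U1)-2,3-dihydro-1-benzofuran-6-carboxylate
Product: 34 (2R,3R)-4-(benzyloxy)-6-(methoxycarbonyl)-2-(U1)-2,3-dihydro-1-benzofuran-3-carboxylic acid, via peroxy acid 33 (not isolated)
Conditions: LiOH·H2O, H2O2 (30%), THF/H2O, 0 °C → rt; then Na2SO3 (aq.); HCl (aq.)
Reagents that add atoms: hydrogen peroxide OO
Why: LiOOH cleavage of the Evans auxiliary at the exocyclic carbonyl, as in step 8, sparing the aryl methyl ester.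

Step 20
Reactants: 34 (2R,3R)-4-(benzyloxy)-6-(methoxycarbonyl)-2-(U1)-2,3-dihydro-1-benzofuran-3-carboxylic acid and 17 1,3-bis(benzyloxy)-5-bromobenzene
Product: 35 methyl (2R,3R)-4-(benzyloxy)-3-[3,5-bis(benzyloxy)phenyl]-2-(U1)-2,3-dihydro-1-benzofuran-6-carboxylate
Conditions: Ir[dF(CF3)ppy]2(dtbbpy)PF6 (2 mol%), NiCl2·glyme (10 mol%), dtbbpy (15 mol%), Cs2CO3, DMF, blue LEDs, rt
Reagents that add atoms: none
Why: Nickel/photoredox decarboxylative arylation as in step 9, where the C3 radical couples anti to the bulky C2 substituent and gives the trans (2R,3R) ring.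

Step 21
Reactants: 35 methyl (2R,3R)-4-(benzyloxy)-3-[3,5-bis(benzyloxy)phenyl]-2-(U1)-2,3-dihydro-1-benzofuran-6-carboxylate
Product: 36 [(2R,3R)-4-(benzyloxy)-3-[3,5-bis(benzyloxy)phenyl]-2-(U1)-2,3-dihydro-1-benzofuran-6-yl]methanol
Conditions: i-Bu2AlH (3 equiv), CH2Cl2, −78 → 0 °C; potassium sodium tartrate (aq.)
Reagents that add atoms: none
Why: Hydride reduction of the only carbonyl group left, the aryl methyl ester, to the benzylic alcohol.

Step 22
Reactants: 36 [(2R,3R)-4-(benzyloxy)-3-[3,5-bis(benzyloxy)phenyl]-2-(U1)-2,3-dihydro-1-benzofuran-6-yl]methanol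
Product: 37 (2R,3R)-4-(benzyloxy)-3-[3,5-bis(benzyloxy)phenyl]-2-(U1)-2,3-dihydro-1-benzofuran-6-carbaldehyde
Conditions: MnO2 (activated), CH2Cl2, rt
Reagents that add atoms: none
Why: Selective MnO2 oxidation of the benzylic alcohol to the aldehyde without acid or base.

Step 23
Reactants: 9 2,4-bis(benzyloxy)benzaldehyde
Product: 38 [2,4-bis(benzyloxy)phenyl]methanol
Conditions: NaBH4, MeOH/THF, 0 °C
Reagents that add atoms: none
Why: Borohydride reduction of the aldehyde to the benzylic alcohol.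

Step 24
Reactants: 38 [2,4-bis(benzyloxy)phenyl]methanol
Product: 39 diethyl [2,4-bis(benzyloxy)benzyl]phosphonate
Conditions: P(OEt)3 (3 equiv), ZnI2 (1.5 equiv), THF, 66 °C
Reagents that add atoms: triethyl phosphite CCOP(OCC)OCC
Why: ZnI2-mediated Michaelis–Arbuzov-type phosphonylation, in which the electron-rich benzylic alcohol ionises, is captured at phosphorus and the phosphonium loses an ethyl group.

Step 25
Reactants: 37 (2R,3R)-4-(benzyloxy)-3-[3,5-bis(benzyloxy)phenyl]-2-(U1)-2,3-dihydro-1-benzofuran-6-carbaldehyde and 39 diethyl [2,4-bis(benzyloxy)benzyl]phosphonate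
Product: 41 (2R,3R)-4-(benzyloxy)-3-[3,5-bis(benzyloxy)phenyl]-6-{(E)-2-[2,4-bis(benzyloxy)phenyl]ethenyl}-2-(U1)-2,3-dihydro-1-benzofuran, via sodium phosphonate carbanion 40 (not isolated)
Conditions: NaH, THF, 0 °C → rt
Reagents that add atoms: none
Why: Horner–Wadsworth–Emmons olefination, where reversible addition of the benzylic phosphonate anion and syn-elimination of phosphate give the (E)-stilbene.

Step 26
Reactants: 41 deca-O-benzyl derivative of the target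
Product: 42 target
Conditions: BCl3 (1 M in CH2Cl2, 30 equiv), C6HMe5 (40 equiv), CH2Cl2, −78 °C; then MeOH/H2O
Reagents that add atoms: none
Why: Lewis-acid debenzylation with pentamethylbenzene as benzyl-cation scavenger removes all ten benzyl ethers at low temperature without reducing the stilbene, and the trans rings are the thermodynamic isomers so they persist.

**Compound list**

1 | methyl 5-bromo-2,4-dihydroxybenzoate | COC(=O)c1cc(Br)c(O)cc1O | starting material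
2 | methyl 5-bromo-2-hydroxy-4-(methoxymethoxy)benzoate | COC(=O)c1cc(Br)c(OCOC)cc1O | intermediate
3 | methyl 2-(benzyloxy)-5-bromo-4-(methoxymethoxy)benzoate | COC(=O)c1cc(Br)c(OCOC)cc1OCc1ccccc1 | intermediate
4 | methyl 2-(benzyloxy)-5-(2-ethoxy-2-oxoethyl)-4-(methoxymethoxy)benzoate | CCOC(=O)Cc1cc(C(=O)OC)c(OCc2ccccc2)cc1OCOC | intermediate
5 | 2-[4-(benzyloxy)-5-(methoxycarbonyl)-2-(methoxymethoxy)phenyl]acetic acid | OC(=O)Cc1cc(C(=O)OC)c(OCc2ccccc2)cc1OCOC | intermediate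
6 | (R)-4-benzyloxazolidin-2-one | O=C1N[C@H](Cc2ccccc2)CO1 | starting material
7 | 2-[4-(benzyloxy)-5-(methoxycarbonyl)-2-(methoxymethoxy)phenyl]acetic pivalic anhydride | CC(C)(C)C(=O)OC(=O)Cc1cc(C(=O)OC)c(OCc2ccccc2)cc1OCOC | intermediate
8 | (R)-4-benzyl-3-{2-[4-(benzyloxy)-5-(methoxycarbonyl)-2-(methoxymethoxy)phenyl]acetyl}oxazolidin-2-one | O=C(Cc1cc(C(=O)OC)c(OCc2ccccc2)cc1OCOC)N1[C@H](Cc2ccccc2)COC1=O | intermediate
9 | 2,4-bis(benzyloxy)benzaldehyde | O=Cc1ccc(OCc2ccccc2)cc1OCc1ccccc1 | starting material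
10 | Z-dibutylboron enolate of 8 | CCCCB(CCCC)O/C(N1[C@H](Cc2ccccc2)COC1=O)=C\c1cc(C(=O)OC)c(OCc2ccccc2)cc1OCOC | intermediate
11 | O-dibutylboryl derivative (boron aldolate) of 12 | O=C(N1[C@H](Cc2ccccc2)COC1=O)[C@H](c1cc(C(=O)OC)c(OCc2ccccc2)cc1OCOC)[C@@H](OB(CCCC)CCCC)c1ccc(OCc2ccccc2)cc1OCc1ccccc1 | intermediate
12 | (R)-4-benzyl-3-[(2R,3R)-2-[4-(benzyloxy)-5-(methoxycarbonyl)-2-(methoxymethoxy)phenyl]-3-[2,4-bis(benzyloxy)phenyl]-3-hydroxypropanoyl]oxazolidin-2-one | O=C(N1[C@H](Cc2ccccc2)COC1=O)[C@H](c1cc(C(=O)OC)c(OCc2ccccc2)cc1OCOC)[C@@H](O)c1ccc(OCc2ccccc2)cc1OCc1ccccc1 | intermediate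
13 | (R)-4-benzyl-3-[(2R,3R)-2-[4-(benzyloxy)-2-hydroxy-5-(methoxycarbonyl)phenyl]-3-[2,4-bis(benzyloxy)phenyl]-3-hydroxypropanoyl]oxazolidin-2-one | O=C(N1[C@H](Cc2ccccc2)COC1=O)[C@H](c1cc(C(=O)OC)c(OCc2ccccc2)cc1O)[C@@H](O)c1ccc(OCc2ccccc2)cc1OCc1ccccc1 | intermediate
14 | methyl (2R,3R)-3-{[(R)-4-benzyl-2-oxooxazolidin-3-yl]carbonyl}-6-(benzyloxy)-2-[2,4-bis(benzyloxy)phenyl]-2,3-dihydro-1-benzofuran-5-carboxylate | O=C(N1[C@H](Cc2ccccc2)COC1=O)[C@@H]2c3cc(C(=O)OC)c(OCc4ccccc4)cc3O[C@H]2c1ccc(OCc2ccccc2)cc1OCc1ccccc1 | intermediate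
15 | (2R,3R)-6-(benzyloxy)-2-[2,4-bis(benzyloxy)phenyl]-5-(methoxycarbonyl)-2,3-dihydro-1-benzofuran-3-carboperoxoic acid | OOC(=O)[C@@H]2c3cc(C(=O)OC)c(OCc4ccccc4)cc3O[C@H]2c1ccc(OCc2ccccc2)cc1OCc1ccccc1 | intermediate
16 | (2R,3R)-6-(benzyloxy)-2-[2,4-bis(benzyloxy)phenyl]-5-(methoxycarbonyl)-2,3-dihydro-1-benzofuran-3-carboxylic acid | OC(=O)[C@@H]2c3cc(C(=O)OC)c(OCc4ccccc4)cc3O[C@H]2c1ccc(OCc2ccccc2)cc1OCc1ccccc1 | intermediate
17 | 1,3-bis(benzyloxy)-5-bromobenzene | Brc1cc(OCc2ccccc2)cc(OCc2ccccc2)c1 | starting material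
18 | methyl (2R,3R)-6-(benzyloxy)-2-[2,4-bis(benzyloxy)phenyl]-3-[3,5-bis(benzyloxy)phenyl]-2,3-dihydro-1-benzofuran-5-carboxylate | c1ccccc1COc1cc(OCc2ccccc2)cc([C@@H]2c3cc(C(=O)OC)c(OCc4ccccc4)cc3O[C@H]2c2ccc(OCc3ccccc3)cc2OCc2ccccc2)c1 | intermediate
19 | [(2R,3R)-6-(benzyloxy)-2-[2,4-bis(benzyloxy)phenyl]-3-[3,5-bis(benzyloxy)phenyl]-2,3-dihydro-1-benzofuran-5-yl]methanol | c1ccccc1COc1cc(OCc2ccccc2)cc([C@@H]2c3cc(CO)c(OCc4ccccc4)cc3O[C@H]2c2ccc(OCc3ccccc3)cc2OCc2ccccc2)c1 | intermediate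
20 | (2R,3R)-6-(benzyloxy)-2-[2,4-bis(benzyloxy)phenyl]-3-[3,5-bis(benzyloxy)phenyl]-2,3-dihydro-1-benzofuran-5-carbaldehyde | c1ccccc1COc1cc(OCc2ccccc2)cc([C@@H]2c3cc(C=O)c(OCc4ccccc4)cc3O[C@H]2c2ccc(OCc3ccccc3)cc2OCc2ccccc2)c1 | intermediate
21 | methyl 4-bromo-3,5-dihydroxybenzoate | COC(=O)c1cc(O)c(Br)c(O)c1 | starting material
22 | methyl 4-bromo-3,5-bis(methoxymethoxy)benzoate | COC(=O)c1cc(OCOC)c(Br)c(OCOC)c1 | intermediate
23 | methyl 4-[2-(benzyloxy)-2-oxoethyl]-3,5-bis(methoxymethoxy)benzoate | COC(=O)c1cc(OCOC)c(CC(=O)OCc2ccccc2)c(OCOC)c1 | intermediate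
24 | 2-[4-(methoxycarbonyl)-2,6-bis(methoxymethoxy)phenyl]acetic acid | COC(=O)c1cc(OCOC)c(CC(=O)O)c(OCOC)c1 | intermediate
25 | 2-[4-(methoxycarbonyl)-2,6-bis(methoxymethoxy)phenyl]acetic pivalic anhydride | COC(=O)c1cc(OCOC)c(CC(=O)OC(=O)C(C)(C)C)c(OCOC)c1 | intermediate
26 | (R)-4-benzyl-3-{2-[4-(methoxycarbonyl)-2,6-bis(methoxymethoxy)phenyl]acetyl}oxazolidin-2-one | COC(=O)c1cc(OCOC)c(CC(=O)N2[C@H](Cc3ccccc3)COC2=O)c(OCOC)c1 | intermediate
27 | Z-dibutylboron enolate of 26 | CCCCB(CCCC)O/C(N1[C@H](Cc2ccccc2)COC1=O)=C\c1c(OCOC)cc(C(=O)OC)cc1OCOC | intermediate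
28 | O-dibutylboryl derivative (boron aldolate) of 29 | c1ccccc1COc1cc(OCc2ccccc2)cc([C@@H]2c3cc([C@H](OB(CCCC)CCCC)[C@@H](c4c(OCOC)cc(C(=O)OC)cc4OCOC)C(=O)N4[C@H](Cc5ccccc5)COC4=O)c(OCc4ccccc4)cc3O[C@H]2c2ccc(OCc3ccccc3)cc2OCc2ccccc2)c1 | intermediate
29 | (R)-4-benzyl-3-[(2R,3R)-3-hydroxy-2-[4-(methoxycarbonyl)-2,6-bis(methoxymethoxy)phenyl]-3-(U1)propanoyl]oxazolidin-2-one | c1ccccc1COc1cc(OCc2ccccc2)cc([C@@H]2c3cc([C@H](O)[C@@H](c4c(OCOC)cc(C(=O)OC)cc4OCOC)C(=O)N4[C@H](Cc5ccccc5)COC4=O)c(OCc4ccccc4)cc3O[C@H]2c2ccc(OCc3ccccc3)cc2OCc2ccccc2)c1 | intermediate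
30 | (R)-4-benzyl-3-[(2R,3R)-2-[2,6-dihydroxy-4-(methoxycarbonyl)phenyl]-3-hydroxy-3-(U1)propanoyl]oxazolidin-2-one | c1ccccc1COc1cc(OCc2ccccc2)cc([C@@H]2c3cc([C@H](O)[C@@H](c4c(O)cc(C(=O)OC)cc4O)C(=O)N4[C@H](Cc5ccccc5)COC4=O)c(OCc4ccccc4)cc3O[C@H]2c2ccc(OCc3ccccc3)cc2OCc2ccccc2)c1 | intermediate
31 | methyl (2R,3R)-3-{[(R)-4-benzyl-2-oxooxazolidin-3-yl]carbonyl}-4-hydroxy-2-(U1)-2,3-dihydro-1-benzofuran-6-carboxylate | c1ccccc1COc1cc(OCc2ccccc2)cc([C@@H]2c3cc([C@@H]4Oc5cc(C(=O)OC)cc(O)c5[C@H]4C(=O)N4[C@H](Cc5ccccc5)COC4=O)c(OCc4ccccc4)cc3O[C@H]2c2ccc(OCc3ccccc3)cc2OCc2ccccc2)c1 | intermediate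
32 | methyl (2R,3R)-3-{[(R)-4-benzyl-2-oxooxazolidin-3-yl]carbonyl}-4-(benzyloxy)-2-(U1)-2,3-dihydro-1-benzofuran-6-carboxylate | c1ccccc1COc1cc(OCc2ccccc2)cc([C@@H]2c3cc([C@@H]4Oc5cc(C(=O)OC)cc(OCc6ccccc6)c5[C@H]4C(=O)N4[C@H](Cc5ccccc5)COC4=O)c(OCc4ccccc4)cc3O[C@H]2c2ccc(OCc3ccccc3)cc2OCc2ccccc2)c1 | intermediate
33 | (2R,3R)-4-(benzyloxy)-6-(methoxycarbonyl)-2-(U1)-2,3-dihydro-1-benzofuran-3-carboperoxoic acid | c1ccccc1COc1cc(OCc2ccccc2)cc([C@@H]2c3cc([C@@H]4Oc5cc(C(=O)OC)cc(OCc6ccccc6)c5[C@H]4C(=O)OO)c(OCc4ccccc4)cc3O[C@H]2c2ccc(OCc3ccccc3)cc2OCc2ccccc2)c1 | intermediate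
34 | (2R,3R)-4-(benzyloxy)-6-(methoxycarbonyl)-2-(U1)-2,3-dihydro-1-benzofuran-3-carboxylic acid | c1ccccc1COc1cc(OCc2ccccc2)cc([C@@H]2c3cc([C@@H]4Oc5cc(C(=O)OC)cc(OCc6ccccc6)c5[C@H]4C(=O)O)c(OCc4ccccc4)cc3O[C@H]2c2ccc(OCc3ccccc3)cc2OCc2ccccc2)c1 | intermediate
35 | methyl (2R,3R)-4-(benzyloxy)-3-[3,5-bis(benzyloxy)phenyl]-2-(U1)-2,3-dihydro-1-benzofuran-6-carboxylate | c1ccccc1COc1cc(OCc2ccccc2)cc([C@@H]2c3cc([C@@H]4Oc5cc(C(=O)OC)cc(OCc6ccccc6)c5[C@H]4c4cc(OCc5ccccc5)cc(OCc5ccccc5)c4)c(OCc4ccccc4)cc3O[C@H]2c2ccc(OCc3ccccc3)cc2OCc2ccccc2)c1 | intermediate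
36 | [(2R,3R)-4-(benzyloxy)-3-[3,5-bis(benzyloxy)phenyl]-2-(U1)-2,3-dihydro-1-benzofuran-6-yl]methanol | c1ccccc1COc1cc(OCc2ccccc2)cc([C@@H]2c3cc([C@@H]4Oc5cc(CO)cc(OCc6ccccc6)c5[C@H]4c4cc(OCc5ccccc5)cc(OCc5ccccc5)c4)c(OCc4ccccc4)cc3O[C@H]2c2ccc(OCc3ccccc3)cc2OCc2ccccc2)c1 | intermediate
37 | (2R,3R)-4-(benzyloxy)-3-[3,5-bis(benzyloxy)phenyl]-2-(U1)-2,3-dihydro-1-benzofuran-6-carbaldehyde | c1ccccc1COc1cc(OCc2ccccc2)cc([C@@H]2c3cc([C@@H]4Oc5cc(C=O)cc(OCc6ccccc6)c5[C@H]4c4cc(OCc5ccccc5)cc(OCc5ccccc5)c4)c(OCc4ccccc4)cc3O[C@H]2c2ccc(OCc3ccccc3)cc2OCc2ccccc2)c1 | intermediate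
38 | [2,4-bis(benzyloxy)phenyl]methanol | OCc1ccc(OCc2ccccc2)cc1OCc1ccccc1 | intermediate
39 | diethyl [2,4-bis(benzyloxy)benzyl]phosphonate | CCOP(=O)(OCC)Cc1ccc(OCc2ccccc2)cc1OCc1ccccc1 | intermediate
40 | sodium [2,4-bis(benzyloxy)phenyl](diethoxyphosphoryl)methanide | [Na+].CCOP(=O)(OCC)[CH-]c1ccc(OCc2ccccc2)cc1OCc1ccccc1 | intermediate
41 | (2R,3R)-4-(benzyloxy)-3-[3,5-bis(benzyloxy)phenyl]-6-{(E)-2-[2,4-bis(benzyloxy)phenyl]ethenyl}-2-(U1)-2,3-dihydro-1-benzofuran | c1ccccc1COc1cc(OCc2ccccc2)cc([C@@H]2c3cc([C@@H]4Oc5cc(/C=C/c6ccc(OCc7ccccc7)cc6OCc6ccccc6)cc(OCc6ccccc6)c5[C@H]4c4cc(OCc5ccccc5)cc(OCc5ccccc5)c4)c(OCc4ccccc4)cc3O[C@H]2c2ccc(OCc3ccccc3)cc2OCc2ccccc2)c1 | intermediate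
42 | 4-[(E)-2-[(2R,3R)-3-(3,5-dihydroxyphenyl)-2-[(2R,3R)-2-(2,4-dihydroxyphenyl)-3-(3,5-dihydroxyphenyl)-6-hydroxy-2,3-dihydro-1-benzofuran-5-yl]-4-hydroxy-2,3-dihydro-1-benzofuran-6-yl]ethenyl]benzene-1,3-diol | Oc1cc(O)cc([C@@H]2c3cc([C@@H]4Oc5cc(/C=C/c6ccc(O)cc6O)cc(O)c5[C@H]4c4cc(O)cc(O)c4)c(O)cc3O[C@H]2c2ccc(O)cc2O)c1 | target

**Totals and weak points**

Total step count: 26. Longest linear sequence: 20 steps (steps 1–11, 16–22, 25, 26).

The three steps most likely to fail: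

Step 13 (Negishi coupling at the bromide flanked by two MOM ethers). If the zinc enolate does not couple, the two-carbon side chain is brought in as an allyl group. Setting out from 22, Suzuki–Miyaura coupling with allylboronic acid pinacol ester (Pd(PPh3)4, CsF, THF, 70 °C) gives methyl 4-allyl-3,5-bis(methoxymethoxy)benzoate F1. Oxidative cleavage of its alkene (RuCl3 cat., NaIO4, MeCN/EtOAc/H2O) gives acid 24 directly, where the route resumes at step 15.

Step 16 (boron aldol of the doubly ortho-substituted imide with the bulky aldehyde). If the hindered enolate does not add, the C2–C3 bond of the second ring is made by a Michael addition/ring closure, and the acid and arylation stages of unit 2 are bypassed. Setting out from alcohol 19, treatment with tetrahydrothiophene and HBF4·OEt2 in CH2Cl2 gives 1-[(U1)methyl]tetrahydrothiophenium tetrafluoroborate F2. In parallel, 22 after bromine–magnesium exchange (i-PrMgCl·LiCl, THF, −20 °C) is added to 3,5-bis(benzyloxy)benzaldehyde to give methyl 4-{[3,5-bis(benzyloxy)phenyl](hydroxy)methyl}-3,5-bis(methoxymethoxy)benzoate F3. Sodium p-toluenesulfinate in aqueous formic acid at 40 °C removes both MOM groups and converts F3 into methyl 4-{[3,5-bis(benzyloxy)phenyl](tosyl)methyl}-3,5-dihydroxybenzoate F4. With Cs2CO3 in CH2Cl2, F2 and F4 react by base-induced conjugate addition and ring closure (formal [4+1] annulation) to give methyl (2R,3R)-3-[3,5-bis(benzyloxy)phenyl]-4-hydroxy-2-(U1)-2,3-dihydro-1-benzofuran-6-carboxylate F5. The new ring forms trans but without control by the remote centres, so the (2S,3S)-ring diastereomer has to be removed by chromatography. Benzylation of F5 (BnBr, K2CO3, acetone) gives 35, and the route resumes at step 21.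

Step 20 (decarboxylative arylation at the hindered C3 of unit 2). If the photoredox coupling gives mainly protodecarboxylation or poor conversion, the acid is pre-activated and coupled with an aryl nucleophile. Setting out from acid 34, N-hydroxyphthalimide and N,N'-diisopropylcarbodiimide (DMAP cat., CH2Cl2) give the 1,3-dioxoisoindolin-2-yl ester of 34 F6. Nickel-catalysed decarboxylative Negishi-type coupling (NiCl2·glyme, dtbbpy, THF/DMF, rt) with [3,5-bis(benzyloxy)phenyl]zinc chloride F7 (made from 17 with Mg, then ZnCl2) again places the aryl group trans to the C2 substituent and gives 35, where the route resumes at step 21.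

**Further compounds**

F1 | step 13 | methyl 4-allyl-3,5-bis(methoxymethoxy)benzoate | COC(=O)c1cc(OCOC)c(CC=C)c(OCOC)c1
F2 | step 16 | 1-[(U1)methyl]tetrahydrothiophenium tetrafluoroborate | c1ccccc1COc1cc(OCc2ccccc2)cc([C@@H]2c3cc(C[S+]4CCCC4)c(OCc4ccccc4)cc3O[C@H]2c2ccc(OCc3ccccc3)cc2OCc2ccccc2)c1.F[B-](F)(F)F
F3 | step 16 | methyl 4-{[3,5-bis(benzyloxy)phenyl](hydroxy)methyl}-3,5-bis(methoxymethoxy)benzoate (racemic carbinol) | COC(=O)c1cc(OCOC)c(C(O)c2cc(OCc3ccccc3)cc(OCc3ccccc3)c2)c(OCOC)c1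
F4 | step 16 | methyl 4-{[3,5-bis(benzyloxy)phenyl](tosyl)methyl}-3,5-dihydroxybenzoate (racemic) | COC(=O)c1cc(O)c(C(c2cc(OCc3ccccc3)cc(OCc3ccccc3)c2)S(=O)(=O)c2ccc(C)cc2)c(O)c1
F5 | step 16 | methyl (2R,3R)-3-[3,5-bis(benzyloxy)phenyl]-4-hydroxy-2-(U1)-2,3-dihydro-1-benzofuran-6-carboxylate | c1ccccc1COc1cc(OCc2ccccc2)cc([C@@H]2c3cc([C@@H]4Oc5cc(C(=O)OC)cc(O)c5[C@H]4c4cc(OCc5ccccc5)cc(OCc5ccccc5)c4)c(OCc4ccccc4)cc3O[C@H]2c2ccc(OCc3ccccc3)cc2OCc2ccccc2)c1
F6 | step 20 | 1,3-dioxoisoindolin-2-yl (2R,3R)-4-(benzyloxy)-6-(methoxycarbonyl)-2-(U1)-2,3-dihydro-1-benzofuran-3-carboxylate | c1ccccc1COc1cc(OCc2ccccc2)cc([C@@H]2c3cc([C@@H]4Oc5cc(C(=O)OC)cc(OCc6ccccc6)c5[C@H]4C(=O)ON4C(=O)c5ccccc5C4=O)c(OCc4ccccc4)cc3O[C@H]2c2ccc(OCc3ccccc3)cc2OCc2ccccc2)c1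
F7 | step 20 | [3,5-bis(benzyloxy)phenyl]zinc chloride | Cl[Zn]c1cc(OCc2ccccc2)cc(OCc2ccccc2)c1
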